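## Retrosynthetic overview

1. The endgame removes the phenol silyl group, makes the chromene C3=C4 by DDQ dehydrogenation of a chroman, and makes the butenolide C=C by sulfoxide syn-elimination from an α-phenylthio-γ-lactone, which masks the base-sensitive butenolide.
2. The pyran ring is the second ring formed. An enantiopure tertiary alcohol closes onto an aryl bromide by intramolecular Pd C(aryl)–O coupling, so the C2–O bond is never broken.
3. The chain CH2–CH= bond comes from a B-alkyl Suzuki coupling of a tertiary vinyl carbinol (left half) with an (E)-vinyl iodide (right half). This fixes the E-trisubstituted alkene.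
4. The left half comes from 4-bromo-3,5-dimethylphenol (one CH3 becomes a benzylic Grignard) and (S)-2-methylglycidol (chromene stereocentre), followed by epoxide to vinyl carbinol conversion.
5. The right half contains the first ring formed, the lactone. It comes from (R)-epichlorohydrin (butenolide stereocentre) and acetylide, then methylalumination/iodination, then epoxide opening by an α-phenylthio acid dianion.

**Assumption:** the α-carbon (C3) of lactones 16–18 is an inconsequential epimer mixture that is destroyed in Step 13. TIPS = triisopropylsilyl.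

## Left half

**Step 1**
Reactants: 1, 4-bromo-3,5-dimethylphenol
Product: 2, (4-bromo-3,5-dimethylphenoxy)triisopropylsilane
Conditions: TIPSCl, imidazole, DMF, rt
Reagents that add atoms: TIPSCl, CC(C)[Si](Cl)(C(C)C)C(C)C
Why: This is a standard phenol silylation, and TIPS is the most base-stable common aryl silyl ether, so it survives the Grignard, ylide, aqueous phosphate and Cs2CO3 steps.

**Step 2**
Reactants: 2
Product: 3, [4-bromo-3-(bromomethyl)-5-methylphenoxy]triisopropylsilane
Conditions: NBS (1.0 equiv), AIBN (5 mol %), PhCF3, 85 °C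
Reagents that add atoms: NBS, O=C1CCC(=O)N1Br
Why: Wohl–Ziegler bromination of one of two equivalent benzylic methyls works because the para position is blocked and the bulky OTIPS shields the ortho carbons from ionic ring bromination.

**Step 3**
Reactants: 3; 4, (S)-2-methylglycidol
Product: 5, (2R)-4-[2-bromo-3-methyl-5-(TIPSO)phenyl]-2-methylbutane-1,2-diol
Conditions: (i) 3, Mg, Et2O, 0 °C; (ii) 4 (pre-deprotonated with MeMgCl, 1.0 equiv, −78 °C), CuI (10 mol %), THF, −40 → 0 °C
Reagents that add atoms: none
Why: In this Cu-catalysed Grignard epoxide opening the benzylic reagent attacks only the unsubstituted epoxide CH2, so the quaternary C–O stereocentre of 4 is carried over untouched and the descriptor changes S→R by CIP priority only.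

**Step 4**
Reactants: 5
Product: 6, (2R)-2-{2-[2-bromo-3-methyl-5-(TIPSO)phenyl]ethyl}-2-methyloxirane
Conditions: NaH, N-tosylimidazole, THF, 0 °C → rt
Reagents that add atoms: none
Why: Selective primary sulfonylation followed by intramolecular Williamson closure by the tertiary alkoxide leaves the stereogenic C–O bond intact.

**Step 5**
Reactants: 6
Product: 7, (3R)-5-[2-bromo-3-methyl-5-(TIPSO)phenyl]-3-methylpent-1-en-3-ol
Conditions: Me3S+I− (4 equiv), n-BuLi (3.8 equiv), THF, −10 °C → rt
Reagents that add atoms: trimethylsulfonium iodide, C[S+](C)C.[I-] (delivers CH2)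
Why: In this one-carbon epoxide-to-allylic-alcohol homologation, dimethylsulfonium methylide opens the epoxide at CH2 and a second ylide equivalent eliminates Me2S, so the stereocentre is not involved.

## Right half

**Step 6**
Reactants: 8, (R)-epichlorohydrin; 9, acetylene
Product: 10, (2R)-1-chloropent-4-yn-2-ol
Conditions: acetylene (excess), n-BuLi, THF, −78 °C; BF3·OEt2; then 8, −78 °C
Reagents that add atoms: none
Why: BF3-promoted acetylide opening of the epoxide occurs at the terminal CH2, so the carbinol configuration comes directly from 8.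

**Step 7**
Reactants: 10
Product: 11, (2R,4E)-1-chloro-5-iodo-4-methylpent-4-en-2-ol
Conditions: Me3Al (3 equiv), Cp2ZrCl2 (0.25 equiv), CH2Cl2, 0 °C → rt; then I2, THF, −30 °C
Reagents that add atoms: trimethylaluminium, C[Al](C)C (CH3); iodine, II (I)
Why: Zr-catalysed Negishi carboalumination adds Me–Al syn, with Me on the internal carbon and Al on the terminal carbon, and iodinolysis with retention gives only the (E)-iodide.

**Step 8**
Reactants: 11
Product: 12, (2R)-2-[(2E)-3-iodo-2-methylprop-2-en-1-yl]oxirane
Conditions: K2CO3, MeOH, 0 °C → rt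
Reagents that add atoms: none
Why: The chlorohydrin closes by an intramolecular Williamson reaction in which the alkoxide displaces the primary chloride, so the C–O stereocentre is retained.

**Step 9**
Reactants: 13, (phenylsulfanyl)acetic acid; 14, 5-bromo-2-methylpent-2-ene
Product: 15, (±)-6-methyl-2-(phenylsulfanyl)hept-5-enoic acid
Conditions: LDA (2.1 equiv), THF, 0 °C; then 14, DMPU, 0 °C → rt; H3O+
Reagents that add atoms: none
Why: The sulfur-stabilised carboxylic acid dianion is C-alkylated by the primary bromide.

**Step 10**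
Reactants: 15; 12
Product: 16, (5R)-5-[(2E)-3-iodo-2-methylprop-2-en-1-yl]-3-(4-methylpent-3-en-1-yl)-3-(phenylsulfanyl)oxolan-2-one (C3 epimers)
Conditions: 15, LDA (2.1 equiv), THF, 0 °C; 12, 0 °C → rt; H3O+; then p-TsOH (cat.), CH2Cl2, rt
Reagents that add atoms: none
Why: The α-thio acid dianion opens the epoxide at the terminal CH2 and the γ-hydroxy acid lactonises by acyl substitution, so C5 keeps the (R) configuration.

## Union and endgame

**Step 11**
Reactants: 7; 16
Product: 17, (5R)-5-{(2E,6S)-8-[2-bromo-3-methyl-5-(TIPSO)phenyl]-6-hydroxy-2,6-dimethyloct-2-en-1-yl}-3-(4-methylpent-3-en-1-yl)-3-(phenylsulfanyl)oxolan-2-one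
Conditions: 7, 9-BBN (2.5 equiv), THF, rt; then aq K3PO4; 16, PdCl2(dppf) (5 mol %), AsPh3, DMF, rt
Reagents that add atoms: none (9-BBN leaves only H)
Why: Anti-Markovnikov hydroboration of the vinyl group is followed by a B-alkyl Suzuki–Miyaura coupling that retains alkene geometry, and at rt the vinyl iodide reacts far faster than the di-ortho-substituted, electron-rich aryl bromide.

**Step 12**
Reactants: 17
Product: 18, (5R)-5-{(2E)-5-[(2S)-2,8-dimethyl-6-(TIPSO)chroman-2-yl]-2-methylpent-2-en-1-yl}-3-(4-methylpent-3-en-1-yl)-3-(phenylsulfanyl)oxolan-2-one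
Conditions: Pd(OAc)2 (5 mol %), 2-(di-tert-butylphosphino)-1,1′-binaphthyl (7 mol %), Cs2CO3, toluene, 80 °C
Reagents that add atoms: none
Why: In this intramolecular Buchwald-type C–O coupling the tertiary alkoxide has no β-hydrogen and bonds through oxygen, giving complete retention at C2, and the lactone has no α-hydrogen to enolise.

**Step 13**
Reactants: 18
Product: 19, (5R)-5-{(2E)-5-[(2S)-2,8-dimethyl-6-(TIPSO)chroman-2-yl]-2-methylpent-2-en-1-yl}-3-(4-methylpent-3-en-1-yl)furan-2(5H)-one
Conditions: mCPBA (1.0 equiv), CH2Cl2, −78 °C; then toluene, CaCO3, 110 °C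
Reagents that add atoms: none retained (the mCPBA oxygen leaves as PhSOH)
Why: Sulfide oxidation outcompetes alkene epoxidation at −78 °C, and thermal sulfoxide syn-elimination gives the endocyclic butenolide under neutral conditions, so C5 is not epimerised and the heating is done before the racemisable chromene exists.

**Step 14**
Reactants: 19
Product: 20, (5R)-5-{(2E)-5-[(2S)-2,8-dimethyl-6-(TIPSO)-2H-chromen-2-yl]-2-methylpent-2-en-1-yl}-3-(4-methylpent-3-en-1-yl)furan-2(5H)-one
Conditions: DDQ (1.5 equiv), benzene, 80 °C, dark
Reagents that add atoms: none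
Why: DDQ abstracts hydride from benzylic C4, whose cation is stabilised by the ortho ring oxygen, and loss of H-3 gives the chromene without touching the quaternary C2.

**Step 15**
Reactants: 20
Product: 21, tuberatolide B
Conditions: TBAF/AcOH (1:1), THF, 0 °C, dark
Reagents that add atoms: none
Why: Buffered fluoride cleaves the aryl silyl ether without enolising the butenolide γ-H or ionising the chromene.

## Compound list

| No. | Name | SMILES | Role |
|---|---|---|---|
| 1 | 4-bromo-3,5-dimethylphenol | Cc1cc(O)cc(C)c1Br | starting material |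
| 2 | (4-bromo-3,5-dimethylphenoxy)triisopropylsilane | Cc1cc(O[Si](C(C)C)(C(C)C)C(C)C)cc(C)c1Br | intermediate |
| 3 | [4-bromo-3-(bromomethyl)-5-methylphenoxy]triisopropylsilane | Cc1cc(O[Si](C(C)C)(C(C)C)C(C)C)cc(CBr)c1Br | intermediate |
| 4 | (S)-2-methylglycidol | OC[C@@]1(C)CO1 | starting material |
| 5 | (2R)-4-aryl-2-methylbutane-1,2-diol | OC[C@](C)(O)CCc1cc(O[Si](C(C)C)(C(C)C)C(C)C)cc(C)c1Br | intermediate |
| 6 | (2R)-2-(2-arylethyl)-2-methyloxirane | Cc1cc(O[Si](C(C)C)(C(C)C)C(C)C)cc(CC[C@]2(C)CO2)c1Br | intermediate |
| 7 | (3R)-5-aryl-3-methylpent-1-en-3-ol | C=C[C@](C)(O)CCc1cc(O[Si](C(C)C)(C(C)C)C(C)C)cc(C)c1Br | intermediate |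
| 8 | (R)-epichlorohydrin | ClC[C@H]1CO1 | starting material |
| 9 | acetylene | C#C | starting material |
| 10 | (2R)-1-chloropent-4-yn-2-ol | ClC[C@H](O)CC#C | intermediate |
| 11 | (2R,4E)-1-chloro-5-iodo-4-methylpent-4-en-2-ol | ClC[C@H](O)C/C(C)=C/I | intermediate |
| 12 | (2R)-2-[(2E)-3-iodo-2-methylallyl]oxirane | C1O[C@@H]1C/C(C)=C/I | intermediate |
| 13 | (phenylsulfanyl)acetic acid | OC(=O)CSc1ccccc1 | starting material |
| 14 | 5-bromo-2-methylpent-2-ene | CC(C)=CCCBr | starting material |
| 15 | (±)-6-methyl-2-(phenylsulfanyl)hept-5-enoic acid | CC(C)=CCCC(Sc1ccccc1)C(=O)O | intermediate |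
| 16 | (5R)-vinyl iodide α-PhS lactone (C3 epimers) | CC(C)=CCCC1(Sc2ccccc2)C[C@@H](C/C(C)=C/I)OC1=O | intermediate |
| 17 | Suzuki product, (6S)-tertiary alcohol aryl bromide | CC(C)=CCCC1(Sc2ccccc2)C[C@@H](C/C(C)=C/CC[C@](C)(O)CCc2cc(O[Si](C(C)C)(C(C)C)C(C)C)cc(C)c2Br)OC1=O | intermediate |
| 18 | (2S)-chroman α-PhS lactone | CC(C)=CCCC1(Sc2ccccc2)C[C@@H](C/C(C)=C/CC[C@@]2(C)CCc3cc(O[Si](C(C)C)(C(C)C)C(C)C)cc(C)c3O2)OC1=O | intermediate |
| 19 | (2S)-chroman (5R)-butenolide, TIPS ether | CC(C)=CCCC1=C[C@@H](C/C(C)=C/CC[C@@]2(C)CCc3cc(O[Si](C(C)C)(C(C)C)C(C)C)cc(C)c3O2)OC1=O | intermediate |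
| 20 | O-TIPS tuberatolide B | CC(C)=CCCC1=C[C@@H](C/C(C)=C/CC[C@@]2(C)C=Cc3cc(O[Si](C(C)C)(C(C)C)C(C)C)cc(C)c3O2)OC1=O | intermediate |
| 21 | tuberatolide B, (5R) butenolide and (2S) chromene | CC(C)=CCCC1=C[C@@H](C/C(C)=C/CC[C@@]2(C)C=Cc3cc(O)cc(C)c3O2)OC1=O | target |

## Step count

- **Total steps:** 15
- **Longest linear sequence:** 10 (Steps 1–5 and 11–15)

## Three steps most likely to fail

1. **Step 12, late C–O coupling on a hindered, electron-rich aryl bromide.**
   - Fallback: form O1–C2 from a phenol oxygen instead of from an aryl halide.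
   - Cyclise 2-[(E)-5-(methoxycarbonyloxy)-3-methylpent-3-enyl]-6-methyl-4-(TIPSO)phenol by Pd-catalysed asymmetric allylic alkylation with a chiral diphosphine to give (R)-2-methyl-2-vinylchroman.
   - Hydroborate that chroman and couple it with 16 as in Step 11. The catalyst then sets the stereocentre and no aryl bromide is needed.

2. **Step 14, DDQ dehydrogenation in the presence of three other alkenes.**
   - Fallback: move the dehydrogenation to the simple 2-methyl-2-vinylchroman from fallback 1, which has only one oxidisable site.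
   - Hydroborate only the terminal vinyl group of the resulting chromene and couple it with the right half.
   - Use the α-phenylseleno analogue of 16, so the butenolide is released by selenoxide elimination at 0 °C and the chromene is never heated.

3. **Step 11, B-alkyl Suzuki coupling with a free γ-hydroxyl, a thioether and an aryl bromide present.**
   - Fallback: join the halves through an alkyne.
   - Open epoxide 6 with lithiated 1-(trimethylsilyl)propyne, carry out the C–O cyclisation early, and desilylate.
   - Open (R)-epichlorohydrin with the lithium acetylide and BF3.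
   - Set the E-trisubstituted alkene by hydroxyl-directed Ru-catalysed trans-hydrostannation followed by methyl Stille coupling.
   - Finish with Steps 8, 10 and 13–15 as written.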